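**Plan**

1. Retrosynthesis: cut the acetate and anisoate C–O bonds, then C8=C9 of the cycloheptene (ring-closing metathesis), then C1–C10 (allylation of a C1=C2 enolate), and finally, in one operation, the cyclopentane bonds C2–C3 and C4–C5. This leaves acylsilane 6 (C2, C1, C5 and the C6–C8 chain) and 3-methylbutan-2-one (C3, C4, isopropyl).
2. Forward: acylsilane chain carrying the C6 carbinol → five-membered ring by a Brook-rearrangement [3+2] annulation → anisoylation → quaternary C1 by allylation → seven-membered ring by metathesis → C2 reduction and acetylation.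
3. Enabling feature: the cyclopentane carries a 1,3-dioxygen pattern (C2–O and C4–O flanking C3) next to the allylic triad C2–C1–C5. C2 can therefore be an acylsilane carbon and C4 the carbonyl of a methyl ketone; silyl migration from C2 to O2 turns C5, the former enone β-carbon, into a nucleophile for the carbonyl carbon C4.
4. Stereochemistry: C6 by catalyst-controlled allylboration; C5 and C4 relayed from the C6 lithium alkoxide in the annulation; C1 by allylation anti to the C5 side chain; C2 by hydride delivery from the C4 hydroxyl. The trans ring fusion follows from C1 and C5.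

Key step: step 5

Remark: aldehyde 1, boronate 5 and (S)-TRIP are taken as purchasable. Atom numbers C1–C10 in the text are those of the daucane skeleton (C1 = ring-fusion C–CH3, C2 = CH–OAc, C3 = CH2, C4 = C(OH)i-Pr, C5 = ring-fusion CH, C6 = CH–O-anisoyl, C7–C10 = the other seven-ring carbons); β is the face of the C1 methyl.

Step 1
Reactants: 1 (E)-4,4-dimethoxy-2-methylbut-2-enal
Product: 2 (E)-1-[dimethyl(phenyl)silyl]-4,4-dimethoxy-2-methylbut-2-en-1-ol (racemic carbinol)
Conditions: PhMe2SiLi, THF, −78 °C; NH4Cl (aq) at −78 °C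
Reagents that add atoms: dimethyl(phenyl)silyllithium, [Li][Si](C)(C)c1ccccc1
Why: 1,2-addition of a silyllithium to the enal carbonyl (the standard entry to α-hydroxysilanes) should give the α-silyl alkoxide, which the cold quench protonates before a Brook rearrangement can start; the racemic carbinol centre is removed in step 2.

Step 2
Reactants: 2 (E)-1-[dimethyl(phenyl)silyl]-4,4-dimethoxy-2-methylbut-2-en-1-ol
Product: 3 (E)-1-[dimethyl(phenyl)silyl]-4,4-dimethoxy-2-methylbut-2-en-1-one
Conditions: Dess–Martin periodinane, NaHCO3, CH2Cl2, 0 °C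
Reagents that add atoms: none
Why: Dess–Martin oxidation of an α-hydroxysilane under buffered, non-basic conditions should give the acylsilane without Brook rearrangement.

Step 3
Reactants: 3 (E)-1-[dimethyl(phenyl)silyl]-4,4-dimethoxy-2-methylbut-2-en-1-one
Product: 4 (E)-4-[dimethyl(phenyl)silyl]-3-methyl-4-oxobut-2-enal
Conditions: oxalic acid (aq), SiO2, CH2Cl2, 20 °C
Reagents that add atoms: water, O
Why: Acid-catalysed acetal hydrolysis should release the enal, since the acylsilane is stable to mild acid and the E-alkene cannot cyclise.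

Step 4
Reactants: 4 (E)-4-[dimethyl(phenyl)silyl]-3-methyl-4-oxobut-2-enal; 5 4,4,5,5-tetramethyl-2-(2-methylprop-2-en-1-yl)-1,3,2-dioxaborolane
Product: 6 (2E,4S)-1-[dimethyl(phenyl)silyl]-4-hydroxy-2,6-dimethylhepta-2,6-dien-1-one
Conditions: (S)-TRIP [(S)-3,3′-bis(2,4,6-triisopropylphenyl)-1,1′-binaphthalene-2,2′-diyl hydrogen phosphate] (5 mol %), toluene, −30 °C; aqueous work-up
Reagents that add atoms: none
Why: Chiral phosphoric acid-catalysed allylboration through a closed six-membered transition state should add the methallyl group to the aldehyde only (the hindered acylsilane carbonyl does not compete), the (S)-catalyst being expected to expose the Si face so that the C6 carbinol forms as (S).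

Step 5
Reactants: 6 (2E,4S)-1-[dimethyl(phenyl)silyl]-4-hydroxy-2,6-dimethylhepta-2,6-dien-1-one; 7 3-methylbutan-2-one
Product: 11 (1S)-1-{(1S,5R)-3-[dimethyl(phenyl)silyloxy]-5-hydroxy-2-methyl-5-(propan-2-yl)cyclopent-2-en-1-yl}-3-methylbut-3-en-1-ol, via lithium enolate 8 (not isolated), via α-silyl dialkoxide 9 (not isolated), via siloxyallyl-lithium 10 (not isolated)
Conditions: LiN(i-Pr)2 (2.2 equiv), 7 (2.2 equiv), THF, −78 °C; add 6; −78 → −30 °C; AcOH at −78 °C
Reagents that add atoms: none
Why: One equivalent of enolate 8 converts the C6 hydroxyl into its lithium alkoxide, a second adds to the acylsilane carbonyl (C2–C3 bond) to give 9, a [1,2]-Brook rearrangement moves silicon from C2 to O2 to give the siloxyallyl-lithium 10, and its terminus C5 attacks the pendant isopropyl ketone carbon C4 (C4–C5 bond). The closest known reaction type is the Brook-rearrangement-mediated [3+2] annulation of β-silyl- or β-thio-substituted acryloylsilanes with lithium enolates of alkyl methyl ketones, which gives 4-hydroxycyclopent-1-enyl silyl ethers of this substitution pattern; here the β-substituent is an oxido-alkyl group. The only ring closed is the cyclopentene, by exo-trig addition of the allyl-anion terminus to the ketone carbonyl (possibly through a reversible cyclopropanolate from attack at C2 that ring-expands to the same alkoxide). C5 and C4 are controlled by the C6 lithium alkoxide: allylic 1,3-strain with the C1 methyl holds H6 in the plane of the allyl system, the O6–Li unit binds the ketone oxygen and delivers C4 to the alkoxide face of C5, and the same lithium bridge places O4 cis to the C6 side chain. The step needs 1,2- rather than 1,4-addition of the enolate (the α-methyl group and the electron-rich oxido-alkyl β-substituent make C5 a poor Michael position), no β-elimination at C6 (an oxide cannot leave, which is why the hydroxyl is left unprotected), and ring closure faster than proton transfer from C3 (intramolecular, as in the known annulation).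

Step 6
Reactants: 11 (1S)-1-{(1S,5R)-3-[dimethyl(phenyl)silyloxy]-5-hydroxy-2-methyl-5-(propan-2-yl)cyclopent-2-en-1-yl}-3-methylbut-3-en-1-ol; 12 4-methoxybenzoyl chloride
Product: 13 (1S)-1-{(1S,5R)-3-[dimethyl(phenyl)silyloxy]-5-hydroxy-2-methyl-5-(propan-2-yl)cyclopent-2-en-1-yl}-3-methylbut-3-en-1-yl 4-methoxybenzoate
Conditions: Et3N, DMAP (cat.), CH2Cl2, 0 → 20 °C
Reagents that add atoms: none
Why: DMAP-catalysed acylation should esterify the secondary C6 hydroxyl only, the tertiary C4 hydroxyl being too hindered and the silyl enol ether stable to the buffered medium.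

Step 7
Reactants: 13 (1S)-1-{(1S,5R)-3-[dimethyl(phenyl)silyloxy]-5-hydroxy-2-methyl-5-(propan-2-yl)cyclopent-2-en-1-yl}-3-methylbut-3-en-1-yl 4-methoxybenzoate; 14 allyl methyl carbonate
Product: 15 (1S)-1-[(1S,2R,5R)-5-hydroxy-2-methyl-3-oxo-5-(propan-2-yl)-2-(prop-2-en-1-yl)cyclopentyl]-3-methylbut-3-en-1-yl 4-methoxybenzoate
Conditions: Pd2(dba)3 (2.5 mol %), dppe (6 mol %), Bu4N[Ph3SiF2] (10 mol %), THF, 25 °C
Reagents that add atoms: none
Why: In this Tsuji allylation of a silyl enol ether, fluoride and the methoxide released from the carbonate should unmask the C1=C2 enolate regiospecifically, and the allylpalladium electrophile should reach C1 on the face anti to the large C5 side chain, setting the quaternary centre with allyl trans and methyl cis to C6.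

Step 8
Reactants: 15 (1S)-1-[(1S,2R,5R)-5-hydroxy-2-methyl-3-oxo-5-(propan-2-yl)-2-(prop-2-en-1-yl)cyclopentyl]-3-methylbut-3-en-1-yl 4-methoxybenzoate
Product: 16 (3R,3aS,4S,8aR)-3-hydroxy-6,8a-dimethyl-1-oxo-3-(propan-2-yl)-1,2,3,3a,4,5,8,8a-octahydroazulen-4-yl 4-methoxybenzoate
Conditions: second-generation Grubbs catalyst RuCl2(=CHPh)(H2IMes)(PCy3) (5 mol %), CH2Cl2 (5 mM), 40 °C
Reagents that add atoms: none
Why: Ring-closing metathesis of the allyl and methallyl arms should close the seven-membered ring as the trisubstituted C8=C9 alkene, the trans arms on C1 and C5 giving the trans ring fusion without a new stereocentre.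

Step 9
Reactants: 16 (3R,3aS,4S,8aR)-3-hydroxy-6,8a-dimethyl-1-oxo-3-(propan-2-yl)-1,2,3,3a,4,5,8,8a-octahydroazulen-4-yl 4-methoxybenzoate
Product: 17 (1S,3R,3aS,4S,8aR)-1,3-dihydroxy-6,8a-dimethyl-3-(propan-2-yl)-1,2,3,3a,4,5,8,8a-octahydroazulen-4-yl 4-methoxybenzoate
Conditions: Me4NBH(OAc)3, AcOH–MeCN, −30 → 0 °C
Reagents that add atoms: none
Why: In this Evans–Saksena reduction the C4 hydroxyl should exchange onto boron and deliver hydride to the β-face of the C2 ketone, giving the anti 1,3-diol with the new C2 hydroxyl α, while ester and alkene are inert to the triacetoxyborohydride.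

Step 10
Reactants: 17 (1S,3R,3aS,4S,8aR)-1,3-dihydroxy-6,8a-dimethyl-3-(propan-2-yl)-1,2,3,3a,4,5,8,8a-octahydroazulen-4-yl 4-methoxybenzoate
Product: 18 (1S,3R,3aS,4S,8aR)-1-acetoxy-3-hydroxy-6,8a-dimethyl-3-(propan-2-yl)-1,2,3,3a,4,5,8,8a-octahydroazulen-4-yl 4-methoxybenzoate (CNP0171090.1)
Conditions: Ac2O, DMAP (cat.), pyridine, CH2Cl2, 25 °C
Reagents that add atoms: acetic anhydride, CC(=O)OC(C)=O
Why: DMAP-catalysed acetylation should esterify the secondary C2 hydroxyl and leave the tertiary C4 hydroxyl free, giving the target.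

**Compound list**

1 | (E)-4,4-dimethoxy-2-methylbut-2-enal | COC(OC)/C=C(\C)C=O | starting material
2 | (E)-1-[dimethyl(phenyl)silyl]-4,4-dimethoxy-2-methylbut-2-en-1-ol (racemic carbinol) | COC(OC)/C=C(\C)C(O)[Si](C)(C)c1ccccc1 | intermediate
3 | (E)-1-[dimethyl(phenyl)silyl]-4,4-dimethoxy-2-methylbut-2-en-1-one | COC(OC)/C=C(\C)C(=O)[Si](C)(C)c1ccccc1 | intermediate
4 | (E)-4-[dimethyl(phenyl)silyl]-3-methyl-4-oxobut-2-enal | O=C/C=C(\C)C(=O)[Si](C)(C)c1ccccc1 | intermediate
5 | 4,4,5,5-tetramethyl-2-(2-methylprop-2-en-1-yl)-1,3,2-dioxaborolane | CC(=C)CB1OC(C)(C)C(C)(C)O1 | starting material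
6 | (2E,4S)-1-[dimethyl(phenyl)silyl]-4-hydroxy-2,6-dimethylhepta-2,6-dien-1-one | C=C(C)C[C@H](O)/C=C(\C)C(=O)[Si](C)(C)c1ccccc1 | intermediate
7 | 3-methylbutan-2-one | CC(=O)C(C)C | starting material
8 | lithium 3-methylbut-1-en-2-olate | [Li]OC(=C)C(C)C | intermediate
9 | dilithium (6E,8S)-5-[dimethyl(phenyl)silyl]-2,6,10-trimethyl-3-oxoundeca-6,10-diene-5,8-diolate (both C5 epimers) | C=C(C)C[C@H](O[Li])/C=C(\C)C(O[Li])(CC(=O)C(C)C)[Si](C)(C)c1ccccc1 | intermediate
10 | lithium (8S)-5-[dimethyl(phenyl)silyloxy]-7-lithio-2,6,10-trimethyl-3-oxoundeca-5,10-dien-8-olate (delocalised siloxyallyl anion, chain carbons 4 and 7 cis on the 5,6-double bond) | C=C(C)C[C@H](O[Li])C([Li])/C(C)=C(\CC(=O)C(C)C)O[Si](C)(C)c1ccccc1 | intermediate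
11 | (1S)-1-{(1S,5R)-3-[dimethyl(phenyl)silyloxy]-5-hydroxy-2-methyl-5-(propan-2-yl)cyclopent-2-en-1-yl}-3-methylbut-3-en-1-ol | C=C(C)C[C@H](O)[C@H]1[C@](O)(C(C)C)CC(O[Si](C)(C)c2ccccc2)=C1C | intermediate
12 | 4-methoxybenzoyl chloride | COc1ccc(cc1)C(Cl)=O | starting material
13 | (1S)-1-{(1S,5R)-3-[dimethyl(phenyl)silyloxy]-5-hydroxy-2-methyl-5-(propan-2-yl)cyclopent-2-en-1-yl}-3-methylbut-3-en-1-yl 4-methoxybenzoate | COc1ccc(C(=O)O[C@@H](CC(C)=C)[C@H]2[C@](O)(C(C)C)CC(O[Si](C)(C)c3ccccc3)=C2C)cc1 | intermediate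
14 | allyl methyl carbonate | COC(=O)OCC=C | starting material
15 | (1S)-1-[(1S,2R,5R)-5-hydroxy-2-methyl-3-oxo-5-(propan-2-yl)-2-(prop-2-en-1-yl)cyclopentyl]-3-methylbut-3-en-1-yl 4-methoxybenzoate | COc1ccc(C(=O)O[C@@H](CC(C)=C)[C@H]2[C@](O)(C(C)C)CC(=O)[C@]2(C)CC=C)cc1 | intermediate
16 | (3R,3aS,4S,8aR)-3-hydroxy-6,8a-dimethyl-1-oxo-3-(propan-2-yl)-1,2,3,3a,4,5,8,8a-octahydroazulen-4-yl 4-methoxybenzoate | COc1ccc(C(=O)O[C@H]2CC(C)=CC[C@@]3(C)C(=O)C[C@@](O)(C(C)C)[C@H]23)cc1 | intermediate
17 | (1S,3R,3aS,4S,8aR)-1,3-dihydroxy-6,8a-dimethyl-3-(propan-2-yl)-1,2,3,3a,4,5,8,8a-octahydroazulen-4-yl 4-methoxybenzoate | COc1ccc(C(=O)O[C@H]2CC(C)=CC[C@@]3(C)[C@@H](O)C[C@@](O)(C(C)C)[C@H]23)cc1 | intermediate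
18 | (1S,3R,3aS,4S,8aR)-1-acetoxy-3-hydroxy-6,8a-dimethyl-3-(propan-2-yl)-1,2,3,3a,4,5,8,8a-octahydroazulen-4-yl 4-methoxybenzoate (CNP0171090.1) | COc1ccc(C(=O)O[C@H]2CC(C)=CC[C@@]3(C)[C@@H](OC(C)=O)C[C@@](O)(C(C)C)[C@H]23)cc1 | target

**Step count and risks**

Total step count: 10. Longest linear sequence: 10 steps (from 1).

Steps most likely to fail:

1. Step 5. The unstabilised siloxyallyl anion may be quenched by proton transfer from the ketone α-position before ring closure; closure may stop at the silicon-bearing carbon without ring expansion; or facial control may be lost if the C6 alkoxide does not bridge lithium to the ketone. Fallback: the C5 nucleophile is made as a stabilised, auxiliary-bearing enolate; the route sets out from aldehyde 4 and comes back at 11. Pinnick oxidation (NaClO2, NaH2PO4, 2-methylbut-2-ene) should give acid F1. The mixed pivalic anhydride (t-BuCOCl, Et3N; then LiCl and (S)-4-benzyl-1,3-oxazolidin-2-one) should give imide F2. Enolate 8 adds to the acylsilane carbonyl of F2, and Brook rearrangement then unmasks a lithium-chelated Z-imide enolate; its face anti to the benzyl group should close onto the ketone in a 5-enolexo aldol to give β-hydroxy imide F3. LiBH4 removes the auxiliary to give diol F4, Dess–Martin oxidation of the primary alcohol gives aldehyde F5, and CH2=C(CH3)CH2MgCl, adding under chelation by the magnesium alkoxide of O4 on the side away from the ring, should give 11.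

2. Step 7. Once the enolate is unmasked, the free tertiary alkoxide may trigger retro-aldol cleavage of C3–C4 in the β-hydroxy ketone, and facial selectivity at C1 may erode. Fallback: the C4 hydroxyl is masked before the quaternary centre is made; the route sets out from 13 and comes back at 15. Et3SiOTf and 2,6-lutidine should give triethylsilyl ether F6; the same allylation with 14 should then give ketone F7, which cannot fragment and whose α-face is still the open one; HF·pyridine frees the hydroxyl to give 15.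

3. Step 9. Exchange of the hindered tertiary hydroxyl onto boron may be slow, so that slow, undirected reduction of the neopentyl ketone erodes the facial selectivity. Fallback: the hydride is tethered covalently to O4; the route sets out from 16 and comes back at 17. (HMe2Si)2NH should give dimethylsilyl ether F8; BF3·OEt2 at −78 °C should activate the ketone for hydride transfer from silicon within the tether, which can only reach the β-face of C2; HF·pyridine removes the silicon to give 17.

**Further compounds**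

F1 | step 5 | (E)-4-[dimethyl(phenyl)silyl]-3-methyl-4-oxobut-2-enoic acid | OC(=O)/C=C(\C)C(=O)[Si](C)(C)c1ccccc1
F2 | step 5 | (S)-4-benzyl-3-{(E)-4-[dimethyl(phenyl)silyl]-3-methyl-4-oxobut-2-enoyl}-1,3-oxazolidin-2-one | O=C1OC[C@H](Cc2ccccc2)N1C(=O)/C=C(\C)C(=O)[Si](C)(C)c3ccccc3
F3 | step 5 | (S)-4-benzyl-3-{[(1R,5R)-3-[dimethyl(phenyl)silyloxy]-5-hydroxy-2-methyl-5-(propan-2-yl)cyclopent-2-en-1-yl]carbonyl}-1,3-oxazolidin-2-one | O=C1OC[C@H](Cc2ccccc2)N1C(=O)[C@H]3[C@](O)(C(C)C)CC(O[Si](C)(C)c4ccccc4)=C3C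
F4 | step 5 | (1R,2S)-4-[dimethyl(phenyl)silyloxy]-2-(hydroxymethyl)-3-methyl-1-(propan-2-yl)cyclopent-3-en-1-ol | OC[C@H]1[C@](O)(C(C)C)CC(O[Si](C)(C)c2ccccc2)=C1C
F5 | step 5 | (1R,5R)-3-[dimethyl(phenyl)silyloxy]-5-hydroxy-2-methyl-5-(propan-2-yl)cyclopent-2-ene-1-carbaldehyde | O=C[C@H]1[C@](O)(C(C)C)CC(O[Si](C)(C)c2ccccc2)=C1C
F6 | step 7 | (1S)-1-{(1S,5R)-3-[dimethyl(phenyl)silyloxy]-2-methyl-5-(propan-2-yl)-5-(triethylsilyloxy)cyclopent-2-en-1-yl}-3-methylbut-3-en-1-yl 4-methoxybenzoate | COc1ccc(C(=O)O[C@@H](CC(C)=C)[C@H]2[C@](O[Si](CC)(CC)CC)(C(C)C)CC(O[Si](C)(C)c3ccccc3)=C2C)cc1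
F7 | step 7 | (1S)-1-[(1S,2R,5R)-2-methyl-3-oxo-5-(propan-2-yl)-2-(prop-2-en-1-yl)-5-(triethylsilyloxy)cyclopentyl]-3-methylbut-3-en-1-yl 4-methoxybenzoate | COc1ccc(C(=O)O[C@@H](CC(C)=C)[C@H]2[C@](O[Si](CC)(CC)CC)(C(C)C)CC(=O)[C@]2(C)CC=C)cc1
F8 | step 9 | (3R,3aS,4S,8aR)-3-[(dimethylsilyl)oxy]-6,8a-dimethyl-1-oxo-3-(propan-2-yl)-1,2,3,3a,4,5,8,8a-octahydroazulen-4-yl 4-methoxybenzoate | COc1ccc(C(=O)O[C@H]2CC(C)=CC[C@@]3(C)C(=O)C[C@@](O[SiH](C)C)(C(C)C)[C@H]23)cc1
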